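Isochromene numbering is used (O2, C1, C3, C4, C4a, C5–C8, C8a). The carbocycle C4a–C5–C6–C7–C8–C8a is a 2-acetoxy-2-methylcyclohexane-1,3-dione in which C7 is stereogenic only because the C6 and C8 carbonyls sit in different surroundings. The route therefore goes back to achiral 2-hydroxy-2-methylcyclohexane-1,3-dione, and a ketoreductase reduces one of its two enantiotopic carbonyls (the future C6): one hydride transfer fixes the C7 quaternary centre and leaves C8 as the only ketone, which then directs C–C bond formation to C4a and C8a. The pyran ring is closed late by 6-endo attack of the C1 hydroxyl on a C3≡C4 alkyne; chlorine enters C5 last.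

Key step: step 2

Remarks on the chemistry
- Assumption: once the C6 enone is in place, C8a–H is α to C8=O and vinylogous to C6=O and therefore configurationally labile; the 8aR epimer of the bicycle (C1 and the C7 methyl group cis, C7 acetoxy pseudo-axial and clear of both flanking carbonyl dipoles) is taken to be the more stable one and is reached by equilibration in step 16.
- Stereochemical bookkeeping: 2S in 3 is the same spatial arrangement as 7R in 26 (in 3 the ketone carbon outranks the carbinol carbon; in 26 C6 outranks C8 because of chlorine on C5). Without chlorine the same centre is 7S (24, 25).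
- The side-chain centre of 26 is R, the antipode of the unit in natural 2-methylbutan-1-ol. The chain is therefore built from 7, whose CH2Br arm becomes the ethyl group.
- The ylide of step 6 and the phosphonate of step 7 are commercial reagents.

Step 1
Reactants: 1 2-methylcyclohexane-1,3-dione
Product: 2 2-hydroxy-2-methylcyclohexane-1,3-dione
Conditions: DMDO, acetone, 0 °C
Reagents that add atoms: dimethyldioxirane, CC1(C)OO1
Why: Oxygen transfer from the dioxirane to the enol double bond of the β-diketone (a Rubottom-type α-hydroxylation without prior silylation) gives the achiral tertiary α-ketol under neutral conditions that avoid α-ketol rearrangement.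

Step 2
Reactants: 2 2-hydroxy-2-methylcyclohexane-1,3-dione
Product: 3 (2S,3S)-2,3-dihydroxy-2-methylcyclohexan-1-one
Conditions: ketoreductase (NADPH-dependent, chosen by panel screening), NADP+ (cat.), i-PrOH, potassium phosphate buffer pH 6.5, 30 °C
Reagents that add atoms: none
Why: The enzyme binds NADPH and the dione, transfers the C4 hydride of the dihydronicotinamide to one face of one carbonyl while the catalytic tyrosine protonates the oxygen, and isopropanol regenerates the cofactor. The closest known reaction type is the ketoreductase or yeast desymmetrisation of 2,2-disubstituted cyclohexane-1,3-diones to 3-hydroxy ketones. No ring is closed and no skeletal bond is formed. The carbinol centre (future C6) is set by the face of hydride delivery and the quaternary centre (future C7) by the choice between the two enantiotopic carbonyls, both under control of the active site, so that a single reduction creates two stereocentres. The step needs attack on the pro-R carbonyl only, with the new hydroxyl cis to the tertiary one, and no second reduction; the OH/CH3 pair at C2 differs in polarity and hydrogen bonding more than in size, which is what the screened enzyme must read, and the free hydroxyl keeps the substrate small and water-soluble. Buffer at pH 6.5 and 30 °C protects the α-hydroxy-β-diketone from retro-Claisen opening and α-ketol rearrangement.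

Step 3
Reactants: 3 (2S,3S)-2,3-dihydroxy-2-methylcyclohexan-1-one
Product: 4 (3aS,7aS)-2,2,3a-trimethylhexahydro-1,3-benzodioxol-4-one
Conditions: Me2C(OMe)2, PPTS (cat.), CH2Cl2, 23 °C
Reagents that add atoms: 2,2-dimethoxypropane, COC(C)(C)OC
Why: Acid-catalysed transketalisation of the cis-1,2-diol gives the cis-fused dioxolane, which masks the future C6 and C7 oxygens against the enolate chemistry at C8 and leaves both stereocentres untouched.

Step 4
Reactants: 4 (3aS,7aS)-2,2,3a-trimethylhexahydro-1,3-benzodioxol-4-one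
Product: 6 (3aS,7aS)-2,2,3a-trimethyl-7,7a-dihydro-1,3-benzodioxol-4(3aH)-one, via trimethylsilyl enol ether 5 (not isolated)
Conditions: LDA, TMSCl, THF, −78 °C; then Pd(OAc)2 (10 mol %), O2, DMSO, 23 °C
Reagents that add atoms: none
Why: Saegusa–Ito dehydrogenation, in which the ketone can enolise only toward C8a because C7 is quaternary and the palladium enolate loses the C4a hydride to give the C8a=C4a enone without touching C6 or C7.

Step 5
Reactants: 7 (S)-3-bromo-2-methylpropan-1-ol
Product: 8 (R)-2-methylbutan-1-ol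
Conditions: MeMgBr (3 equiv), Li2CuCl4 (5 mol %), THF, −20 → 0 °C
Reagents that add atoms: methylmagnesium bromide, C[Mg]Br
Why: Copper-catalysed cross-coupling of the Grignard reagent with the primary bromide of the magnesium alkoxide (Kochi coupling) turns CH2Br into ethyl at a carbon next to the stereocentre, which is retained (the descriptor changes from S to R only through the priority rules).

Step 6
Reactants: 8 (R)-2-methylbutan-1-ol
Product: 10 (2E,4R)-2,4-dimethylhex-2-enal, via (R)-2-methylbutanal 9 (not isolated)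
Conditions: TEMPO (cat.), KBr, NaOCl, NaHCO3, toluene/H2O, 0 °C; dried toluene layer, then Ph3P=C(CH3)CHO, 80 °C
Reagents that add atoms: 2-(triphenyl-λ5-phosphanylidene)propanal, CC(C=O)=P(c1ccccc1)(c1ccccc1)c1ccccc1
Why: Anelli oxidation gives the volatile, epimerisable aldehyde, which is used in solution in a Wittig reaction with the formyl-stabilised, non-basic ylide, whose reversible addition makes the trisubstituted alkene E while the α-stereocentre is never exposed to base.

Step 7
Reactants: 10 (2E,4R)-2,4-dimethylhex-2-enal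
Product: 11 trimethyl[(3E,5E,7R)-5,7-dimethylnona-3,5-dien-1-yn-1-yl]silane
Conditions: (EtO)2P(O)CH2C≡CSiMe3, LiHMDS, THF, −78 → 0 °C
Reagents that add atoms: diethyl [3-(trimethylsilyl)prop-2-yn-1-yl]phosphonate, CCOP(=O)(OCC)CC#C[Si](C)(C)C
Why: Horner–Wadsworth–Emmons olefination with the preformed propargylic phosphonate anion gives the conjugated enyne with the new disubstituted double bond E, the anion adding to the aldehyde faster than it can deprotonate the γ-position.

Step 8
Reactants: 11 trimethyl[(3E,5E,7R)-5,7-dimethylnona-3,5-dien-1-yn-1-yl]silane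
Product: 12 (3E,5E,7R)-5,7-dimethylnona-3,5-dien-1-yne
Conditions: K2CO3, MeOH, 23 °C
Reagents that add atoms: none
Why: Methoxide-mediated protodesilylation of the alkynylsilane frees the terminal alkyne needed for metalation and leaves the diene and the stereocentre alone.

Step 9
Reactants: 6 (3aS,7aS)-2,2,3a-trimethyl-7,7a-dihydro-1,3-benzodioxol-4(3aH)-one; 12 (3E,5E,7R)-5,7-dimethylnona-3,5-dien-1-yne
Product: 16 (3aS,5S,6S,7aS)-6-[(3E,5E,7R)-5,7-dimethylnona-3,5-dien-1-yn-1-yl]-5-(hydroxymethyl)-2,2,3a-trimethylhexahydro-1,3-benzodioxol-4-one, via lithium acetylide 13 (not isolated), via alkynylzinc bromide 14 (not isolated), via silyl enol ether 15 (not isolated)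
Conditions: 12, n-BuLi, THF, −78 °C; ZnBr2, 0 °C; then 6, TBSOTf, Et2O, −40 °C; then aq. HCHO, Yb(OTf)3 (20 mol %), THF, 23 °C
Reagents that add atoms: formaldehyde, C=O
Why: Silyl-triflate-promoted 1,4-addition of the alkynylzinc bromide (cuprates do not transfer alkynyl groups) places the dienynyl group on C4a, and a lanthanide-triflate-catalysed Mukaiyama aldol reaction of the C8/C8a silyl enol ether with aqueous formaldehyde installs C1 regiospecifically; the alkynyl group should enter anti to the dioxolane and CH2OH trans to it, but C4a later becomes sp2 and C8a is re-set in step 16, so neither selectivity is critical.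

Step 10
Reactants: 16 (hydroxymethyl ketone, name as in step 9)
Product: 17 (3aS,5S,6S,7aS)-5-({[tert-butyl(diphenyl)silyl]oxy}methyl)-6-[(3E,5E,7R)-5,7-dimethylnona-3,5-dien-1-yn-1-yl]-2,2,3a-trimethylhexahydro-1,3-benzodioxol-4-one
Conditions: TBDPSCl, imidazole, CH2Cl2, 0 → 23 °C
Reagents that add atoms: tert-butyl(chloro)diphenylsilane, CC(C)(C)[Si](Cl)(c1ccccc1)c1ccccc1
Why: Silylation of the primary hydroxyl under weakly basic conditions (no retro-aldol, no β-elimination) installs a group that survives the aqueous acid, oxidation and acetylation of steps 11 to 13.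

Step 11
Reactants: 17 (silyl ether, name as in step 10)
Product: 18 (2S,3S,5S,6S)-6-({[tert-butyl(diphenyl)silyl]oxy}methyl)-5-[(3E,5E,7R)-5,7-dimethylnona-3,5-dien-1-yn-1-yl]-2,3-dihydroxy-2-methylcyclohexan-1-one
Conditions: 1 M aq. HCl, THF, 23 °C
Reagents that add atoms: none
Why: Acid hydrolysis of the dioxolane frees the C6/C7 diol while the primary TBDPS ether, the β-silyloxy ketone and the dienyne are stable to dilute acid.

Step 12
Reactants: 18 (diol, name as in step 11)
Product: 19 (2S,4S,5S)-4-({[tert-butyl(diphenyl)silyl]oxy}methyl)-5-[(3E,5E,7R)-5,7-dimethylnona-3,5-dien-1-yn-1-yl]-2-hydroxy-2-methylcyclohexane-1,3-dione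
Conditions: IBX, DMSO, 23 °C
Reagents that add atoms: none
Why: IBX oxidises the secondary C6 carbinol of the vicinal diol to the ketone without glycol cleavage, and the tertiary C7 hydroxyl cannot be oxidised.

Step 13
Reactants: 19 (hydroxy diketone, name as in step 12)
Product: 20 (1S,3S,4S)-3-({[tert-butyl(diphenyl)silyl]oxy}methyl)-4-[(3E,5E,7R)-5,7-dimethylnona-3,5-dien-1-yn-1-yl]-1-methyl-2,6-dioxocyclohexyl acetate
Conditions: Ac2O, Sc(OTf)3 (5 mol %), MeCN, −20 °C
Reagents that add atoms: acetic anhydride, CC(=O)OC(C)=O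
Why: Lewis-acid-catalysed acetylation esterifies the hindered tertiary hydroxyl with retention at C7 and avoids the amine bases that could trigger α-ketol rearrangement or retro-Claisen opening of the 2-hydroxy-1,3-dione.

Step 14
Reactants: 20 (diketone acetate, name as in step 13)
Product: 22 (1S,5S)-5-({[tert-butyl(diphenyl)silyl]oxy}methyl)-4-[(3E,5E,7R)-5,7-dimethylnona-3,5-dien-1-yn-1-yl]-1-methyl-2,6-dioxocyclohex-3-en-1-yl acetate, via trimethylsilyl enol ether 21 (not isolated)
Conditions: TMSOTf, Et3N, CH2Cl2, −78 → −20 °C; then Pd(OAc)2 (1.1 equiv), MeCN, 23 °C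
Reagents that add atoms: none
Why: Saegusa–Ito dehydrogenation, in which soft enolisation silylates the C6 ketone toward its unhindered C5 methylene (C7 is quaternary and the C8 ketone could only enolise toward the hindered C8a methine) and β-hydride loss from C4a gives the C4a=C5 enone in conjugation with the alkyne without strong base, so that acetate and silyl ether survive.

Step 15
Reactants: 22 (enynone, name as in step 14)
Product: 23 (1S,5S)-4-[(3E,5E,7R)-5,7-dimethylnona-3,5-dien-1-yn-1-yl]-5-(hydroxymethyl)-1-methyl-2,6-dioxocyclohex-3-en-1-yl acetate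
Conditions: HF·pyridine, THF, 0 → 23 °C
Reagents that add atoms: none
Why: Fluoride cleavage of the silyl ether in an acidic, non-nucleophilic medium frees the C1 hydroxyl without hydrolysing the acetate or opening a base-induced elimination path at C8a.

Step 16
Reactants: 23 (hydroxy enynone, name as in step 15)
Product: 25 (7S,8aR)-3-[(1E,3E,5R)-3,5-dimethylhepta-1,3-dien-1-yl]-7-methyl-6,8-dioxo-6,7,8,8a-tetrahydro-1H-isochromen-7-yl acetate, via 8a-epimer 24 (not isolated)
Conditions: Ph3PAuNTf2 (5 mol %), CH2Cl2, 23 °C; then Et3N (0.2 equiv), 23 °C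
Reagents that add atoms: none
Why: Gold-catalysed intramolecular hydroalkoxylation in the 6-endo-dig mode, in which the C1 hydroxyl attacks C3, the alkyne carbon that carries the cation-stabilising dienyl group and is the remote terminus of the enynone (attack at C4 would give a cross-conjugated alkylidene-tetrahydrofuran), after which a trace of amine equilibrates C8a through the C8 enol to the epimer with C1 and the C7 methyl group cis.

Step 17
Reactants: 25 (bicyclic dienone, name as in step 16)
Product: 26 (7R,8aR)-5-chloro-3-[(1E,3E,5R)-3,5-dimethylhepta-1,3-dien-1-yl]-7-methyl-6,8-dioxo-6,7,8,8a-tetrahydro-1H-isochromen-7-yl acetate (CNP0108998.1)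
Conditions: NCS (1.05 equiv), MeCN, 23 °C
Reagents that add atoms: N-chlorosuccinimide, O=C1CCC(=O)N1Cl
Why: Electrophilic chlorination at C5, the α-carbon and most nucleophilic position of the vinylogous ester O2–C3=C4–C4a=C5–C6=O (the reaction type used for late C5 halogenation of azaphilone cores), proceeds under neutral conditions that leave the side-chain diene, C7 and C8a unchanged.

Compound list
1 | 2-methylcyclohexane-1,3-dione | CC1C(=O)CCCC1=O | starting material
2 | 2-hydroxy-2-methylcyclohexane-1,3-dione | CC1(O)C(=O)CCCC1=O | intermediate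
3 | (2S,3S)-2,3-dihydroxy-2-methylcyclohexan-1-one | O[C@H]1CCCC(=O)[C@@]1(C)O | intermediate
4 | (3aS,7aS)-2,2,3a-trimethylhexahydro-1,3-benzodioxol-4-one | CC1(C)O[C@H]2CCCC(=O)[C@@]2(C)O1 | intermediate
5 | (3aS,7aS)-2,2,3a-trimethyl-4-[(trimethylsilyl)oxy]-3a,6,7,7a-tetrahydro-1,3-benzodioxole | CC1(C)O[C@H]2CCC=C(O[Si](C)(C)C)[C@@]2(C)O1 | intermediate
6 | (3aS,7aS)-2,2,3a-trimethyl-7,7a-dihydro-1,3-benzodioxol-4(3aH)-one | CC1(C)O[C@H]2CC=CC(=O)[C@@]2(C)O1 | intermediate
7 | (S)-3-bromo-2-methylpropan-1-ol | BrC[C@@H](C)CO | starting material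
8 | (R)-2-methylbutan-1-ol | CC[C@@H](C)CO | intermediate
9 | (R)-2-methylbutanal | CC[C@@H](C)C=O | intermediate
10 | (2E,4R)-2,4-dimethylhex-2-enal | CC[C@@H](C)/C=C(C)/C=O | intermediate
11 | trimethyl[(3E,5E,7R)-5,7-dimethylnona-3,5-dien-1-yn-1-yl]silane | CC[C@@H](C)/C=C(C)/C=C/C#C[Si](C)(C)C | intermediate
12 | (3E,5E,7R)-5,7-dimethylnona-3,5-dien-1-yne | CC[C@@H](C)/C=C(C)/C=C/C#C | intermediate
13 | [(3E,5E,7R)-5,7-dimethylnona-3,5-dien-1-yn-1-yl]lithium | CC[C@@H](C)/C=C(C)/C=C/C#C[Li] | intermediate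
14 | bromo[(3E,5E,7R)-5,7-dimethylnona-3,5-dien-1-yn-1-yl]zinc | CC[C@@H](C)/C=C(C)/C=C/C#C[Zn]Br | intermediate
15 | (3aS,6S,7aS)-4-{[tert-butyl(dimethyl)silyl]oxy}-6-[(3E,5E,7R)-5,7-dimethylnona-3,5-dien-1-yn-1-yl]-2,2,3a-trimethyl-3a,6,7,7a-tetrahydro-1,3-benzodioxole (alkynyl anti to the dioxolane oxygens) | CC1(C)O[C@H]2C[C@H](C#C/C=C/C(C)=C/[C@H](C)CC)C=C(O[Si](C)(C)C(C)(C)C)[C@@]2(C)O1 | intermediate
16 | (3aS,5S,6S,7aS)-6-[(3E,5E,7R)-5,7-dimethylnona-3,5-dien-1-yn-1-yl]-5-(hydroxymethyl)-2,2,3a-trimethylhexahydro-1,3-benzodioxol-4-one (CH2OH trans to the alkynyl group, expected major isomer) | CC1(C)O[C@H]2C[C@H](C#C/C=C/C(C)=C/[C@H](C)CC)[C@@H](CO)C(=O)[C@@]2(C)O1 | intermediate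
17 | (3aS,5S,6S,7aS)-5-({[tert-butyl(diphenyl)silyl]oxy}methyl)-6-[(3E,5E,7R)-5,7-dimethylnona-3,5-dien-1-yn-1-yl]-2,2,3a-trimethylhexahydro-1,3-benzodioxol-4-one | CC1(C)O[C@H]2C[C@H](C#C/C=C/C(C)=C/[C@H](C)CC)[C@@H](CO[Si](c3ccccc3)(c3ccccc3)C(C)(C)C)C(=O)[C@@]2(C)O1 | intermediate
18 | (2S,3S,5S,6S)-6-({[tert-butyl(diphenyl)silyl]oxy}methyl)-5-[(3E,5E,7R)-5,7-dimethylnona-3,5-dien-1-yn-1-yl]-2,3-dihydroxy-2-methylcyclohexan-1-one | O[C@H]1C[C@H](C#C/C=C/C(C)=C/[C@H](C)CC)[C@@H](CO[Si](c2ccccc2)(c2ccccc2)C(C)(C)C)C(=O)[C@@]1(C)O | intermediate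
19 | (2S,4S,5S)-4-({[tert-butyl(diphenyl)silyl]oxy}methyl)-5-[(3E,5E,7R)-5,7-dimethylnona-3,5-dien-1-yn-1-yl]-2-hydroxy-2-methylcyclohexane-1,3-dione | O=C1C[C@H](C#C/C=C/C(C)=C/[C@H](C)CC)[C@@H](CO[Si](c2ccccc2)(c2ccccc2)C(C)(C)C)C(=O)[C@@]1(C)O | intermediate
20 | (1S,3S,4S)-3-({[tert-butyl(diphenyl)silyl]oxy}methyl)-4-[(3E,5E,7R)-5,7-dimethylnona-3,5-dien-1-yn-1-yl]-1-methyl-2,6-dioxocyclohexyl acetate | O=C1C[C@H](C#C/C=C/C(C)=C/[C@H](C)CC)[C@@H](CO[Si](c2ccccc2)(c2ccccc2)C(C)(C)C)C(=O)[C@@]1(C)OC(C)=O | intermediate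
21 | C6 trimethylsilyl enol ether of 20 (C5=C6, C6–OSiMe3; other centres as in 20) | C[Si](C)(C)OC1=C[C@H](C#C/C=C/C(C)=C/[C@H](C)CC)[C@@H](CO[Si](c2ccccc2)(c2ccccc2)C(C)(C)C)C(=O)[C@@]1(C)OC(C)=O | intermediate
22 | (1S,5S)-5-({[tert-butyl(diphenyl)silyl]oxy}methyl)-4-[(3E,5E,7R)-5,7-dimethylnona-3,5-dien-1-yn-1-yl]-1-methyl-2,6-dioxocyclohex-3-en-1-yl acetate (C8a labile from here on) | O=C1C=C(C#C/C=C/C(C)=C/[C@H](C)CC)[C@@H](CO[Si](c2ccccc2)(c2ccccc2)C(C)(C)C)C(=O)[C@@]1(C)OC(C)=O | intermediate
23 | (1S,5S)-4-[(3E,5E,7R)-5,7-dimethylnona-3,5-dien-1-yn-1-yl]-5-(hydroxymethyl)-1-methyl-2,6-dioxocyclohex-3-en-1-yl acetate | O=C1C=C(C#C/C=C/C(C)=C/[C@H](C)CC)[C@@H](CO)C(=O)[C@@]1(C)OC(C)=O | intermediate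
24 | (7S,8aS)-3-[(1E,3E,5R)-3,5-dimethylhepta-1,3-dien-1-yl]-7-methyl-6,8-dioxo-6,7,8,8a-tetrahydro-1H-isochromen-7-yl acetate | CC[C@@H](C)/C=C(C)/C=C/C1=CC2=CC(=O)[C@](C)(OC(C)=O)C(=O)[C@@H]2CO1 | intermediate
25 | (7S,8aR)-3-[(1E,3E,5R)-3,5-dimethylhepta-1,3-dien-1-yl]-7-methyl-6,8-dioxo-6,7,8,8a-tetrahydro-1H-isochromen-7-yl acetate | CC[C@@H](C)/C=C(C)/C=C/C1=CC2=CC(=O)[C@](C)(OC(C)=O)C(=O)[C@H]2CO1 | intermediate
26 | (7R,8aR)-5-chloro-3-[(1E,3E,5R)-3,5-dimethylhepta-1,3-dien-1-yl]-7-methyl-6,8-dioxo-6,7,8,8a-tetrahydro-1H-isochromen-7-yl acetate | CC[C@@H](C)/C=C(C)/C=C/C1=CC2=C(Cl)C(=O)[C@](C)(OC(C)=O)C(=O)[C@H]2CO1 | target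

Total step count: 17.
Longest linear sequence: 13 steps (steps 1–4 and 9–17; the side-chain branch, steps 5–8 followed by 9–17, is equally long).

Steps most likely to fail

Step 2. What may go wrong: the enzyme may discriminate poorly between the two enantiotopic carbonyls, whose C2 neighbours (OH and CH3) are of similar size, or the dione may open hydrolytically in buffer before it is reduced. The fallback replaces desymmetrisation by kinetic resolution and sets out from 2. Partial reduction with NaBH4 (0.3 equiv, MeOH/CH2Cl2, −78 °C; axial hydride attack on the conformer with axial OH) should give racemic cis-2,3-dihydroxy-2-methylcyclohexan-1-one F1. Acylation with vinyl acetate and immobilised Candida antarctica lipase B (MTBE, 30 °C) is expected, by the usual empirical rule for lipase acylation of secondary alcohols, to esterify the (3R)-carbinol to (1R,2R)-2-hydroxy-2-methyl-3-oxocyclohexyl acetate F2. This leaves (2S,3S)-3, at which the route is rejoined with at most half of the material.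

Step 14. What may go wrong: the C8 ketone may enolise toward C8a in competition with the C6 ketone, which gives the isomeric C4a=C8a enone and double-bond migration. The fallback takes the C8 carbonyl out of play while the enone is made and sets out from 17. NaBH4 (MeOH, 0 °C) should give the C8 alcohol of 17 F3 (either C8 epimer serves). 4-Methoxybenzyl trichloroacetimidate with La(OTf)3 (cat., toluene, 23 °C) gives its 4-methoxybenzyl ether F4. 1 M aq. HCl/THF frees the C6/C7 diol F5, IBX (DMSO, 23 °C) gives the C6 ketone F6, and Ac2O/DMAP/Et3N gives the C7 acetate F7. The only ketone now present can enolise only toward C5, so IBX with 4-methoxypyridine N-oxide (DMSO, 23 °C) gives the C4a=C5 enone F8. DDQ (CH2Cl2/pH 7 buffer, 0 °C) removes the benzyl group to give the C8 alcohol F9, and Dess–Martin periodinane (NaHCO3, CH2Cl2) oxidises it to 22, where the route is rejoined.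

Step 16. What may go wrong: the hydroxyl (or the C8 carbonyl oxygen) may attack C4 in a 5-exo closure, with drift to alkylidene-tetrahydrofuran or furan products; the C8a equilibrium is thermodynamic either way. The fallback makes the C3–O bond by addition–elimination instead of alkyne activation and sets out from 23. Morpholine (1.1 equiv, MeCN, 0 °C) adds in conjugate fashion to C3, the terminus of the enynone, to give the dienaminone F10. PPTS (CH2Cl2, 23 °C) then lets the C1 hydroxyl displace morpholine at C3 through the vinylogous iminium ion, a 6-exo-trig closure that cannot form the five-membered ring. The liberated amine equilibrates C8a, and the route is rejoined at 25.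

Further compounds
F1 | step 2 | racemic cis-2,3-dihydroxy-2-methylcyclohexan-1-one | O[C@H]1CCCC(=O)[C@@]1(C)O.O[C@@H]1CCCC(=O)[C@]1(C)O
F2 | step 2 | (1R,2R)-2-hydroxy-2-methyl-3-oxocyclohexyl acetate | CC(=O)O[C@@H]1CCCC(=O)[C@]1(C)O
F3 | step 14 | C8 alcohol of 17 (17 with CH–OH in place of C8=O, C8 epimers) | CC1(C)O[C@H]2C[C@H](C#C/C=C/C(C)=C/[C@H](C)CC)[C@@H](CO[Si](c3ccccc3)(c3ccccc3)C(C)(C)C)C(O)[C@@]2(C)O1
F4 | step 14 | 4-methoxybenzyl ether of F3 | CC1(C)O[C@H]2C[C@H](C#C/C=C/C(C)=C/[C@H](C)CC)[C@@H](CO[Si](c3ccccc3)(c3ccccc3)C(C)(C)C)C(OCc3ccc(OC)cc3)[C@@]2(C)O1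
F5 | step 14 | C6/C7 diol from F4 (dioxolane removed) | O[C@H]1C[C@H](C#C/C=C/C(C)=C/[C@H](C)CC)[C@@H](CO[Si](c2ccccc2)(c2ccccc2)C(C)(C)C)C(OCc2ccc(OC)cc2)[C@@]1(C)O
F6 | step 14 | C6 ketone from F5 (C7 tertiary alcohol, C8 4-methoxybenzyl ether) | O=C1C[C@H](C#C/C=C/C(C)=C/[C@H](C)CC)[C@@H](CO[Si](c2ccccc2)(c2ccccc2)C(C)(C)C)C(OCc2ccc(OC)cc2)[C@@]1(C)O
F7 | step 14 | C7 acetate of F6 | O=C1C[C@H](C#C/C=C/C(C)=C/[C@H](C)CC)[C@@H](CO[Si](c2ccccc2)(c2ccccc2)C(C)(C)C)C(OCc2ccc(OC)cc2)[C@@]1(C)OC(C)=O
F8 | step 14 | C4a=C5 enone from F7 | O=C1C=C(C#C/C=C/C(C)=C/[C@H](C)CC)[C@@H](CO[Si](c2ccccc2)(c2ccccc2)C(C)(C)C)C(OCc2ccc(OC)cc2)[C@@]1(C)OC(C)=O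
F9 | step 14 | C8 alcohol from F8 (22 with CH–OH in place of C8=O) | O=C1C=C(C#C/C=C/C(C)=C/[C@H](C)CC)[C@@H](CO[Si](c2ccccc2)(c2ccccc2)C(C)(C)C)C(O)[C@@]1(C)OC(C)=O
F10 | step 16 | (1S,5S)-4-[(3E,5E,7R)-5,7-dimethyl-2-(morpholin-4-yl)nona-1,3,5-trien-1-yl]-5-(hydroxymethyl)-1-methyl-2,6-dioxocyclohex-3-en-1-yl acetate (geometry of the aminated double bond immaterial) | O=C1C=C(C=C(N2CCOCC2)/C=C/C(C)=C/[C@H](C)CC)[C@@H](CO)C(=O)[C@@]1(C)OC(C)=O
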